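All runs were generated by integration with constants of no real substance, and the scatter is random.

A flat curve shows that a flask has stopped, not what stopped it.

common to all: starting complex 0.25 M
- birch: incoming ligand 0.17 M; run made earlier
- elm: incoming ligand 0.44 M; run made earlier
- Monday's: incoming ligand 0.200 M; time 2.0 d
- Friday's: incoming ligand 0.625 M; time 2.0 d
- Saturday's: incoming ligand 0.300 M; time 2.0 d

| run | time / h | complex with two exchanged / % | complex with one exchanged / % | starting complex / % |
|---|---|---|---|---|
| birch | 8.00 | 3 | 26 | 72 |
| birch | 15.0 | 4 | 27 | 70 |
| birch | 25.0 | 4 | 27 | 68 |
| birch | 30.0 | 5 | 27 | 68 |
| birch | 40.0 | 4 | 28 | 70 |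
| birch | 50.0 | 3 | 27 | 69 |
| elm | 8.00 | 10 | 39 | 45 |
| elm | 15.0 | 12 | 45 | 42 |
| elm | 25.0 | 14 | 43 | 41 |
| elm | 30.0 | 11 | 42 | 41 |
| elm | 40.0 | 17 | 45 | 40 |
| elm | 50.0 | 16 | 44 | 39 |

(standard deviation of a reading: 1.5 percentage points)

- which of these holds the largest part of the starting complex at the end of Monday's (complex with one exchanged / starting complex / complex with two exchanged / complex with three exchanged)
- which of these holds the largest part of the starting complex at the end of Friday's (complex with one exchanged / starting complex / complex with two exchanged / complex with three exchanged)
- which of these holds the largest part of the starting complex at the end of Saturday's (complex with one exchanged / starting complex / complex with two exchanged / complex with three exchanged)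
- amount of complex with two exchanged at the end of Friday's, in percent of the starting complex charged

- what was read earlier has a scatter of 1.5 percentage points, one standard deviation

Does the level where a flask stops follow the charge of incoming ligand? Take the depth, the decadic logarithm of charged over remaining c(starting complex), and divide it by c(incoming ligand) charged. The last birch reading gives 0.948 M⁻¹. The last elm reading gives 0.929 M⁻¹, although elm was charged 2.59 times as much. Their mean, 0.939 M⁻¹, is a reading with its scatter: the depth per molar, the powers of ten by which c(starting complex) falls per molar of incoming ligand charged.

Where does that leave the new flasks? Starting complex should end at 64.9% of its charge in Monday's, 52.3% in Saturday's and 25.9% in Friday's.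

Which species then leads? By this reckoning Monday's and Saturday's keep a majority as starting complex. By the same reckoning Friday's goes lower than the last elm reading of 39%, and in that elm reading complex with one exchanged stood higher than starting complex, at 44%.

The forecast names starting complex for Monday's, starting complex for Saturday's and complex with one exchanged for Friday's, with 25% of complex with two exchanged in Friday's. Its ground is another one: “Simple stepwise binding fits better”.

The flasks end with starting complex largest in Monday's, starting complex in Saturday's and complex with one exchanged in Friday's, where complex with two exchanged stands at 25.0%.

    starting complex + incoming ligand → leaving ligand + complex with one exchanged (k = 0.00970 M⁻¹ min⁻¹)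
    incoming ligand → decomposed reagent (k = 0.00230 min⁻¹)
    complex with two exchanged + incoming ligand ⇌ leaving ligand + complex with three exchanged (K = 9.10, k = 0.0120 M⁻¹ min⁻¹)
    complex with one exchanged + incoming ligand → leaving ligand + complex with two exchanged (k = 0.00620 M⁻¹ min⁻¹)
    2 starting complex → homo dimer (k = 2.50 × 10⁻⁵ M⁻¹ min⁻¹)

At 0.118 d in Friday's, incoming ligand goes to decomposed reagent 1.9 times as fast as it goes into complex with one exchanged. In Friday's it is the limiting reagent, at 0.24% of its charge at the end. Friday's starting complex ends at 23.7%, a depth per molar of 1.00 M⁻¹ against the 0.939 M⁻¹ read earlier. For the flask like Friday's but with 0.25 M of incoming ligand, 0.939 M⁻¹ gives 58.2% of starting complex, and that flask ends at 57.3%.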